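The plan cuts ring B (C5–C10, drimane numbering) at C5–C6 and C9–C10. Its C6–C7=C8(CH3)–C9–C11 segment is an E-configured dienyl ether in disguise, and its C5–C10(CH3) edge is the methyl-bearing alkene of a methoxy(methyl)benzoquinone that goes on to become ring A. A single catalytic enantioselective Diels–Alder reaction, finished by C5 epimerisation in the same flask, closes ring B, makes both bonds and sets C5, C9 and C10, including the α-oriented C11 arm. Its precursors are the silyl ether of (E)-3-methylpenta-2,4-dienol and 2-methoxy-5-methyl-1,4-benzoquinone. Ring A is then reshaped and the coumarin is attached last.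

Key step: step 3

Assumption: the (S)-prolinol-derived catalyst is taken to leave open the quinone face that gives 10S; the sense is to be confirmed on the first run and the (R)-catalyst used instead if it is the reverse, with nothing else changed.

Conventions: drimane locants throughout (ring A: C1–C5, C10; ring B: C5–C10; C11 is the CH2O carbon on C9). β is the face of the C10 methyl group, α the opposite face. "Decal" names a decalin carrying these locants. "9βH-drimane" is the drimane skeleton with the C9 hydrogen β, so C11 is α.

Step 1
Reactants: 1 (E)-3-methylpent-2-en-4-yn-1-ol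
Product: 2 (E)-tert-butyl[(3-methylpent-2-en-4-yn-1-yl)oxy]diphenylsilane
Conditions: TBDPSCl, imidazole, CH2Cl2, 0 °C → rt
Reagents that add atoms: tert-butyl(chloro)diphenylsilane, CC(C)(C)[Si](Cl)(c1ccccc1)c1ccccc1
Why: Imidazole-promoted silylation of a primary allylic alcohol (silyl ether formation) should be clean; the bulky TBDPS ether, weakly basic at oxygen, is chosen to withstand the acid catalyst of step 3 and the reagents of steps 4–10, and no stereocentre is formed.

Step 2
Reactants: 2 (E)-tert-butyl[(3-methylpent-2-en-4-yn-1-yl)oxy]diphenylsilane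
Product: 3 (E)-tert-butyl[(3-methylpenta-2,4-dien-1-yl)oxy]diphenylsilane
Conditions: H2 (1 atm), Pd/CaCO3 poisoned with Pb(OAc)2, quinoline, hexane–EtOAc, 0 °C → rt, stopped after 1 equiv H2
Reagents that add atoms: none
Why: Alkyne semihydrogenation on lead-poisoned palladium should stop at the alkene because the terminal alkyne binds the surface far more strongly than the diene formed; the E trisubstituted alkene is retained and no stereocentre is formed.

Step 3
Reactants: 3 (E)-tert-butyl[(3-methylpenta-2,4-dien-1-yl)oxy]diphenylsilane; 4 2-methoxy-5-methyl-1,4-benzoquinone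
Product: 6 trans-fused 9α-(tert-butyldiphenylsilyloxymethyl)-3-methoxy-8,10β-dimethyl-5α-decal-2,7-diene-1,4-dione, via cis-fused endo adduct 5 (not isolated)
Conditions: 4 (1.0 equiv), 3 (1.5 equiv), (S)-3,3-diphenyl-1-(2-methylphenyl)tetrahydro-1H,3H-pyrrolo[1,2-c][1,3,2]oxazaborole·HN(SO2CF3)2 (20 mol%), CH2Cl2, −78 → −40 °C; then 1,8-diazabicyclo[5.4.0]undec-7-ene (DBU, 0.5 equiv), argon, −40 °C → rt
Reagents that add atoms: none
Why: The protonated oxazaborolidine is a monodentate boron Lewis acid that should bind the more basic carbonyl of 4, the vinylogous-ester C=O that becomes C1=O, and lower the LUMO of the methyl-bearing alkene (the methoxy-bearing alkene is deactivated by oxygen donation), after which 3 adds in a concerted, asynchronous, suprafacial [4+2] cycloaddition; the closest known reaction type is the oxazaborolidinium-catalysed enantioselective Diels–Alder reaction of alkyl-substituted 1,4-benzoquinones with acyclic dienes. Ring B closes as a six-membered carbocycle in the intermolecular [4+2] mode, C5–C6 forming ahead of C9–C10. The pairing of termini, which the step needs, should follow from the binding site: the carbon β to the bound carbonyl (future C5) is the electrophilic end and takes the unsubstituted, least hindered diene terminus (future C6), the orientation that monodentate boron Lewis acids give with 1-substituted dienes on this quinone, whereas chelating Lewis acids such as SnCl4, which hold the other carbonyl together with the methoxy oxygen and reverse the pairing, are avoided. C10 is set by the quinone face that the aryl groups of the catalyst leave open, and C9 follows from it through the endo transition state and the E geometry of the diene, which put C11 on the side of ring A and anti to the angular methyl. C5 is first formed cis to the C10 methyl by suprafacial addition (5) and is then inverted by DBU through the extended C4 enolate, the trans-fused 6 being expected to prevail because it frees the C11 arm from the concave face of the cis-bicycle. The TBDPS ether, bulky and weakly basic at oxygen, is chosen so that the dienyl C–O bond does not ionise under the acid catalyst at low temperature.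

Step 4
Reactants: 6 trans-fused 9α-(tert-butyldiphenylsilyloxymethyl)-3-methoxy-8,10β-dimethyl-5α-decal-2,7-diene-1,4-dione
Product: 8 9α-(tert-butyldiphenylsilyloxymethyl)-4-hydroxy-8,10β-dimethyl-5α-decal-1,7-dien-3-one, via 1,4-diol 7 (not isolated)
Conditions: LiAlH4, THF, 0 °C; then 1 M aq. HCl, THF, 0 °C → rt
Reagents that add atoms: water, O
Why: Hydride 1,2-reduction of both carbonyls, then acid ionisation of the C1 hydroxyl assisted by the enol ether oxygen and hydrolysis of the resulting oxocarbenium ion (reductive 1,3-carbonyl transposition of a vinylogous ester), should give the C1=C2–C3=O enone with the C4 hydroxyl kept; C5, C9 and C10 are untouched, the C4 carbinol configuration is inconsequential, and the TBDPS ether tolerates cold dilute acid.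

Step 5
Reactants: 8 9α-(tert-butyldiphenylsilyloxymethyl)-4-hydroxy-8,10β-dimethyl-5α-decal-1,7-dien-3-one
Product: 9 4-acetoxy-9α-(tert-butyldiphenylsilyloxymethyl)-8,10β-dimethyl-5α-decal-1,7-dien-3-one
Conditions: Ac2O, pyridine, 4-(dimethylamino)pyridine (cat.), CH2Cl2, rt
Reagents that add atoms: acetic anhydride, CC(=O)OC(C)=O
Why: Nucleophile-catalysed acetylation of the secondary ketol hydroxyl turns the C4 oxygen into a leaving group for reductive cleavage; no stereocentre changes.

Step 6
Reactants: 9 4-acetoxy-9α-(tert-butyldiphenylsilyloxymethyl)-8,10β-dimethyl-5α-decal-1,7-dien-3-one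
Product: 10 9α-(tert-butyldiphenylsilyloxymethyl)-8,10β-dimethyl-5α-decal-1,7-dien-3-one
Conditions: Zn dust (activated), AcOH, 70 °C
Reagents that add atoms: none
Why: Zinc reduction of an α-acyloxy ketone (dissolving-metal reductive cleavage) transfers two electrons to the carbonyl, expels acetate from C4 and gives a zinc dienolate that is protonated at C4; the conjugated C1=C2 and the isolated C7=C8 alkenes are not reduced by zinc in acetic acid.

Step 7
Reactants: 10 9α-(tert-butyldiphenylsilyloxymethyl)-8,10β-dimethyl-5α-decal-1,7-dien-3-one
Product: 12 11-(tert-butyldiphenylsilyloxy)-9βH-drima-1,7-dien-3-one, via 4-monomethyl enone 11 (not isolated)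
Conditions: KOt-Bu (3.5 equiv), MeI (6 equiv), t-BuOH–THF, 0 °C → rt
Reagents that add atoms: iodomethane, CI
Why: Enolate C-alkylation: the enone can enolise only toward C4 (C2 is vinylic, C10 quaternary), so excess base and MeI should methylate C4 twice to the gem-dimethyl group, which is not a stereocentre.

Step 8
Reactants: 12 11-(tert-butyldiphenylsilyloxy)-9βH-drima-1,7-dien-3-one
Product: 13 11-(tert-butyldiphenylsilyloxy)-9βH-drim-7-en-3-one
Conditions: [(Ph3P)CuH]6 (0.4 equiv), H2O (2 equiv), toluene–THF, rt
Reagents that add atoms: none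
Why: Conjugate reduction by a phosphine-stabilised copper hydride delivers hydride to C1 of the enone only and the copper enolate is protonated by water, leaving the ketone, the trisubstituted C7=C8 alkene and the silyl ether alone; no stereocentre is formed.

Step 9
Reactants: 13 11-(tert-butyldiphenylsilyloxy)-9βH-drim-7-en-3-one
Product: 14 11-(tert-butyldiphenylsilyloxy)-9βH-drim-7-en-3α-ol
Conditions: LiBH(s-Bu)3, THF, −78 → 0 °C; then H2O
Reagents that add atoms: none
Why: Diastereoselective ketone reduction with a bulky trialkylborohydride: the reagent should approach C3 along the equatorial trajectory, away from the axial hydrogens at C1 and C5 on the α face, so the new hydrogen is equatorial (β) and the hydroxyl axial (3α), as is usual for 4,4-dimethyl-3-oxo trans-decalins.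

Step 10
Reactants: 14 11-(tert-butyldiphenylsilyloxy)-9βH-drim-7-en-3α-ol
Product: 15 3α-acetoxy-11-(tert-butyldiphenylsilyloxy)-9βH-drim-7-ene
Conditions: Ac2O, 4-(dimethylamino)pyridine, pyridine, 50 °C
Reagents that add atoms: acetic anhydride, CC(=O)OC(C)=O
Why: Nucleophile-catalysed acetylation is strong enough for the hindered axial alcohol beside the gem-dimethyl group and leaves the C3–O bond intact, so the 3α configuration is retained.

Step 11
Reactants: 15 3α-acetoxy-11-(tert-butyldiphenylsilyloxy)-9βH-drim-7-ene
Product: 16 3α-acetoxy-9βH-drim-7-en-11-ol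
Conditions: Bu4NF, AcOH (1:1), THF, rt → 40 °C
Reagents that add atoms: none
Why: Fluoride-mediated Si–O cleavage is driven by the Si–F bond, and buffering with acetic acid keeps the medium non-basic so that the C3 acetate neither hydrolyses nor migrates.

Step 12
Reactants: 16 3α-acetoxy-9βH-drim-7-en-11-ol; 17 isofraxidin (7-hydroxy-6,8-dimethoxy-2H-chromen-2-one)
Product: 18 7-[(3α-acetoxy-9βH-drim-7-en-11-yl)oxy]-6,8-dimethoxy-2H-chromen-2-one (target)
Conditions: PPh3, diisopropyl azodicarboxylate, toluene, 0 → 50 °C
Reagents that add atoms: none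
Why: Mitsunobu etherification: the primary C11 alcohol is activated as its alkoxyphosphonium ion and displaced by the acidic 7-hydroxyl of isofraxidin (a phenol well within the acidity range of the reaction) in an SN2 step at a CH2 group, so no stereocentre is involved and the axial acetate and the lactone are spectators.

Compound list
1 | (E)-3-methylpent-2-en-4-yn-1-ol | C#C/C(C)=C/CO | starting material
2 | (E)-tert-butyl[(3-methylpent-2-en-4-yn-1-yl)oxy]diphenylsilane | C#C/C(C)=C/CO[Si](c1ccccc1)(c1ccccc1)C(C)(C)C | intermediate
3 | (E)-tert-butyl[(3-methylpenta-2,4-dien-1-yl)oxy]diphenylsilane | C=C/C(C)=C/CO[Si](c1ccccc1)(c1ccccc1)C(C)(C)C | intermediate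
4 | 2-methoxy-5-methyl-1,4-benzoquinone | COC1=CC(=O)C(C)=CC1=O | starting material
5 | cis-fused endo adduct: 9α-(tert-butyldiphenylsilyloxymethyl)-3-methoxy-8,10β-dimethyl-5β-decal-2,7-diene-1,4-dione (5β-H, 9β-H; not isolated) | CC(C)(C)[Si](c1ccccc1)(c1ccccc1)OC[C@@H]2C(C)=CC[C@@H]3C(=O)C(OC)=CC(=O)[C@]23C | intermediate
6 | trans-fused 9α-(tert-butyldiphenylsilyloxymethyl)-3-methoxy-8,10β-dimethyl-5α-decal-2,7-diene-1,4-dione (5α-H, 9β-H) | CC(C)(C)[Si](c1ccccc1)(c1ccccc1)OC[C@@H]2C(C)=CC[C@H]3C(=O)C(OC)=CC(=O)[C@]23C | intermediate
7 | 9α-(tert-butyldiphenylsilyloxymethyl)-3-methoxy-8,10β-dimethyl-5α-decal-2,7-diene-1,4-diol (carbinol configurations at C1 and C4 not controlled; not isolated) | CC(C)(C)[Si](c1ccccc1)(c1ccccc1)OC[C@@H]2C(C)=CC[C@H]3C(O)C(OC)=CC(O)[C@]23C | intermediate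
8 | 9α-(tert-butyldiphenylsilyloxymethyl)-4-hydroxy-8,10β-dimethyl-5α-decal-1,7-dien-3-one (C4 configuration not controlled) | CC(C)(C)[Si](c1ccccc1)(c1ccccc1)OC[C@@H]2C(C)=CC[C@H]3C(O)C(=O)C=C[C@]23C | intermediate
9 | 4-acetoxy-9α-(tert-butyldiphenylsilyloxymethyl)-8,10β-dimethyl-5α-decal-1,7-dien-3-one (C4 configuration not controlled) | CC(C)(C)[Si](c1ccccc1)(c1ccccc1)OC[C@@H]2C(C)=CC[C@H]3C(OC(C)=O)C(=O)C=C[C@]23C | intermediate
10 | 9α-(tert-butyldiphenylsilyloxymethyl)-8,10β-dimethyl-5α-decal-1,7-dien-3-one | CC(C)(C)[Si](c1ccccc1)(c1ccccc1)OC[C@@H]2C(C)=CC[C@H]3CC(=O)C=C[C@]23C | intermediate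
11 | 9α-(tert-butyldiphenylsilyloxymethyl)-4,8,10β-trimethyl-5α-decal-1,7-dien-3-one (C4 epimers; not isolated) | CC(C)(C)[Si](c1ccccc1)(c1ccccc1)OC[C@@H]2C(C)=CC[C@H]3C(C)C(=O)C=C[C@]23C | intermediate
12 | 11-(tert-butyldiphenylsilyloxy)-9βH-drima-1,7-dien-3-one | CC(C)(C)[Si](c1ccccc1)(c1ccccc1)OC[C@@H]2C(C)=CC[C@H]3C(C)(C)C(=O)C=C[C@]23C | intermediate
13 | 11-(tert-butyldiphenylsilyloxy)-9βH-drim-7-en-3-one | CC(C)(C)[Si](c1ccccc1)(c1ccccc1)OC[C@@H]2C(C)=CC[C@H]3C(C)(C)C(=O)CC[C@]23C | intermediate
14 | 11-(tert-butyldiphenylsilyloxy)-9βH-drim-7-en-3α-ol | CC(C)(C)[Si](c1ccccc1)(c1ccccc1)OC[C@@H]2C(C)=CC[C@H]3C(C)(C)[C@H](O)CC[C@]23C | intermediate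
15 | 3α-acetoxy-11-(tert-butyldiphenylsilyloxy)-9βH-drim-7-ene | CC(C)(C)[Si](c1ccccc1)(c1ccccc1)OC[C@@H]2C(C)=CC[C@H]3C(C)(C)[C@H](OC(C)=O)CC[C@]23C | intermediate
16 | 3α-acetoxy-9βH-drim-7-en-11-ol | OC[C@@H]1C(C)=CC[C@H]2C(C)(C)[C@H](OC(C)=O)CC[C@]12C | intermediate
17 | isofraxidin (7-hydroxy-6,8-dimethoxy-2H-chromen-2-one) | COc1cc2ccc(=O)oc2c(OC)c1O | starting material
18 | 7-[(3α-acetoxy-9βH-drim-7-en-11-yl)oxy]-6,8-dimethoxy-2H-chromen-2-one, (3R,5R,9R,10S) | COc1cc2ccc(=O)oc2c(OC)c1OC[C@@H]1C(C)=CC[C@H]2C(C)(C)[C@H](OC(C)=O)CC[C@]12C | target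

Total step count: 12. Longest linear sequence: 12 steps (1 → 18); 4 and 17 are bought and enter directly.

Steps most likely to fail

Step 3. The catalyst may bind the other quinone carbonyl, the one flanked by the alkene hydrogen, which would pair the diene termini the other way round. Face discrimination may be weak because the reacting alkene lies on the far side of the bound carbonyl. The C3 methyl of the diene works against the directing effect of the substituted terminus and may erode regioselectivity. The strong acid may also ionise the dienyl silyl ether before cycloaddition. The fallback sets out from 3 and 4 and returns at 6. BF3·OEt2 (1 equiv, CH2Cl2, −20 °C) is a monodentate Lewis acid whose preference for the vinylogous-ester carbonyl of this quinone is established. It would give 5 as a racemate together with its mirror-image cis adduct F1. DBU in the same flask would then give 6 together with its mirror-image trans adduct F2. Preparative chromatography on a chiral stationary phase (amylose carbamate phase, supercritical CO2–MeOH) would deliver 6. Stereocontrol then rests on resolution and not on the catalyst.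

Step 12. Displacement at the β-branched C11 alkoxyphosphonium ion by a phenoxide flanked by two methoxy groups may be slow, so that elimination toward C9 or alkylation of the reduced azodicarboxylate takes over. The fallback sets out from 16 and returns at 18. Tf2O and 2,6-lutidine (CH2Cl2, −78 °C) would give the C11 triflate F3, which is not stored but treated at once with 17 and Cs2CO3 (DMF, −20 → 0 °C) to give 18 by Williamson etherification. A sulfonate leaving group made beforehand thus replaces the redox condensation.

Step 7. The second methylation has to place a methyl group axial and syn to the C10 methyl; it may stall after the first alkylation or turn to O-methylation of the hindered enolate. The fallback sets out from 10 and returns at 12. LiN(i-Pr)2 and one equivalent of MeI (THF, −78 °C) would give 11, now isolated. LiN(i-Pr)2 and Me3SiCl would convert it into the cross-conjugated silyl dienol ether F4. Simmons–Smith cyclopropanation (Et2Zn, CH2I2, CH2Cl2, 0 °C), fastest at the electron-rich enol ether alkene, would give the siloxycyclopropane F5. NaOH in MeOH would then open the cyclopropanolate at its CH2–C3 bond, which turns the added CH2 into the second C4 methyl and gives 12. The hindered C–C bond is thus made by carbenoid addition to an alkene and not by enolate alkylation.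

Further compounds
F1 | step 3 | mirror-image cis adduct (enantiomer of 5, not isolated) | CC(C)(C)[Si](c1ccccc1)(c1ccccc1)OC[C@H]2C(C)=CC[C@H]3C(=O)C(OC)=CC(=O)[C@@]23C
F2 | step 3 | mirror-image trans adduct (enantiomer of 6) | CC(C)(C)[Si](c1ccccc1)(c1ccccc1)OC[C@H]2C(C)=CC[C@@H]3C(=O)C(OC)=CC(=O)[C@@]23C
F3 | step 12 | C11 triflate: 3α-acetoxy-9βH-drim-7-en-11-yl trifluoromethanesulfonate | O=S(=O)(OC[C@@H]1C(C)=CC[C@H]2C(C)(C)[C@H](OC(C)=O)CC[C@]12C)C(F)(F)F
F4 | step 7 | silyl dienol ether: 9α-(tert-butyldiphenylsilyloxymethyl)-4,8,10β-trimethyl-3-(trimethylsilyloxy)-5α-decal-1,3,7-triene | CC(C)(C)[Si](c1ccccc1)(c1ccccc1)OC[C@@H]2C(C)=CC[C@H]3C(C)=C(O[Si](C)(C)C)C=C[C@]23C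
F5 | step 7 | siloxycyclopropane: 3,4-methano adduct of F4 (cyclopropane across C3–C4, face not controlled) | CC(C)(C)[Si](c1ccccc1)(c1ccccc1)OC[C@@H]2C(C)=CC[C@H]3C4(C)CC4(O[Si](C)(C)C)C=C[C@]23C
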